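Two things are asked of these flasks: a row of end values and the shape of that row.

1. amount of target at the end, in percent of the substrate charged for alder, birch, maple, cedar, oak, in this order
2. how that number moves from the first to the last of them (rises, then falls / hardly changes / falls all the way / falls, then rises / rises all the way)

| setting | Tuesday's | Wednesday's | alder | birch | maple | cedar | oak |
|---|---|---|---|---|---|---|---|
| substrate | 0.10 M | 0.10 M | 0.10 M | 0.10 M | 0.10 M | 0.10 M | 0.10 M |
| partner | 0.45 equiv | 2.9 equiv | 0.400 equiv | 0.600 equiv | 1.00 equiv | 1.50 equiv | 2.50 equiv |
| remark | run made earlier | run made earlier |  |  |  |  |  |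
| time |  |  | 2.0 d | 2.0 d | 2.0 d | 2.0 d | 2.0 d |

- the earlier runs were read with a standard deviation of 1 percentage point
- on the list of suspects stand: partner + target -> over-reaction product; open intermediate + second intermediate -> target; partner -> second intermediate; target <-> isomer of the product; substrate -> open intermediate
- "hardly changes" means that all values lie within two and a half points (for a concentration: within two and a half percent of the largest)

| run | time / h | target / % |
|---|---|---|
| Tuesday's | 6.00 | 1.6 |
| Tuesday's | 12.0 | 7.5 |
| Tuesday's | 15.0 | 7.1 |
| Tuesday's | 25.0 | 10.2 |
| Tuesday's | 30.0 | 10.4 |
| Wednesday's | 2.50 | 0 |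
| Wednesday's | 6.00 | 13.5 |
| Wednesday's | 12.0 | 28.1 |
| Wednesday's | 20.0 | 29.9 |
| Wednesday's | 25.0 | 27.4 |
| Wednesday's | 30.0 | 21.7 |

(standard deviation of a reading: 1 percentage point)

I start from the balance of the reagent charged in the smaller amount, called the limiting reagent. On the list of suspects, a target is built from one open intermediate and one second intermediate. The first comes from one substrate, the second from one partner. The isomer of the product and the over-reaction product both descend from target, so the three together stay within the smaller charge. With 0.400 equiv in alder, that charge allows 40.0% of the substrate charged: call this the ceiling C, the smaller of the partner equivalents and one, in percent of the substrate charged.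

Now let F be a target reading divided by C. Tuesday's run, with C = 45.0%, reads 10.4% at 30.0 h, so F = 23.1%. Wednesday's run, with C = 100%, peaks in its readings at 29.9%, so F = 29.9%, then sinks to 21.7%. Both readings lie lower than C, so target is leaving or waiting somewhere. If Tuesday's level holds to 2.0 d, my own figure for alder is C times F, or 9.24%. C rises up to maple and stays flat after it, while Wednesday's run falls late, so I expect the row to rise and then fall.

The forecast gives 9.5%, 13%, 18%, 20% and 13%, with the shape rises, then falls. Its grounds are that “low loadings are partner-starved and high loadings are over-reacted”.

The flasks give 6.39%, 9.11%, 12.8%, 13.9% and 10.7%, and the shape is rises, then falls. The shape agrees, but the row lies lower than the forecast at each point, and alder lies lower than my 9.24%.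

    partner + target → over-reaction product (k = 2.00 × 10⁻⁴ /M/s)
    open intermediate + second intermediate → target (k = 2.20 × 10⁻⁴ /M/s)
    partner → second intermediate (k = 3.40 × 10⁻⁵ /s)
    target ⇌ isomer of the product (K = 16.0, k = 2.40 × 10⁻⁵ /s)
    substrate → open intermediate (k = 5.80 × 10⁻⁵ /s)

The gap under C has a proven reason. Without the reaction of target to isomer of the product, both ways, alder ends at 33.3% rather than 6.39%, which moves F from 16.0% to 83.2% of its C; this is the largest single effect there, not the whole of it. Oak has C = 100%, with substrate now the limiting reagent, and the same reaction is the main reason for its shortfall: F is 10.7% with the reaction and 76.4% without it.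

(The earlier runs and the new flask were computed with constants of no real substance; scatter was added.)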